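Percent of the charge is the unit to count in with this flask, which is epsilon followed on to 10 min. Beta, charged with twice as much of each hand, stands at nearly the same percentages at the same times: the share in neither product at 5.00 min reads 16.4% in epsilon and 15.8% in beta.

| flask | left-handed substrate | right-handed substrate | gas | remark | time |
|---|---|---|---|---|---|
| epsilon | 0.26 M | 0.26 M | 15 mM (held) | the very flask that is asked about, followed so far |  |
| beta | 0.52 M | 0.52 M | 15 mM (held) | run made earlier |  |
| flask | 0.26 M | 0.26 M | 15 mM (held) |  | 10 min |

| run | time / min | left-handed product / % | right-handed product / % |
|---|---|---|---|
| epsilon | 1.00 | 26.9 | 12.5 |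
| epsilon | 2.00 | 38.0 | 20.2 |
| epsilon | 3.00 | 44.8 | 24.7 |
| epsilon | 4.00 | 48.0 | 29.5 |
| epsilon | 5.00 | 50.3 | 33.3 |
| beta | 0.667 | 19.6 | 8.0 |
| beta | 2.00 | 37.4 | 18.9 |
| beta | 3.00 | 44.1 | 24.8 |
| beta | 5.00 | 51.0 | 33.2 |
| beta | 8.00 | 55.2 | 38.5 |

(each reading ± 0.5 percentage points)

- partner is single-handed; left-handed substrate and right-handed substrate are mirror images of each other, charged as a racemate, each of them at the stated concentration
- at the start none of the gas is in solution
- what has gone into achiral form counts as reacted
- an excess is the difference of the two amounts in percent of their sum
- an excess is below zero if the other one leads
- the handed part of partner does not stay in what it makes, so the products of the two hands are mirror images too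

- excess of left-handed product over right-handed product in the product at 1.0 min
- excess of left-handed product over right-handed product in the product at 10 min
- part of the left-handed substrate and right-handed substrate charged together that has reacted at 10 min

So I freeze the partner at a steady level, and each hand then loses a fixed fraction per minute, its own for each hand (pseudo-first-order). Two extremes can be solved in the head. If the hands never cross, each product stops at the amount of its own hand and the excess ends at zero. If they cross at once, the excess stays level at its early value, which beta reads as 42.0% at 0.667 min. Beta lies between: its left-handed product reads 55.2% at 8.00 min, beyond its own hand's share, yet its excess has sunk to 17.8%.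

For the early excess in this flask I take the reading at 1.0 min, 36.5%. For the end I watch the share in neither product. In beta it falls to 6.30% at 8.00 min, which reads as 2.26 min, the late half-life of the unfinished part in beta. Frozen, and with this flask taken to follow beta, it leaves about 3.41% at 10 min. Left-handed product took 44.2% of beta's late gain, and the same split gives this flask an estimated excess of 16.9%. I put reacted at 96.6% or a little more, as any achiral form in that unfinished part counts as reacted.

The forecast gives 37.5%, 16.8% and 97%, holding that “some substrate crosses over, probably through the achiral form”, and its early excess stands above my reading.

The flask gives excesses of 40.2% and 16.2%, with 97.7% reacted.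

    partner + left-handed substrate → left-handed product (k = 63.0 L mol⁻¹ min⁻¹)
    partner + right-handed substrate → right-handed product (k = 21.0 L mol⁻¹ min⁻¹)
    left-handed substrate ⇌ achiral form (K = 0.480, k = 0.200 min⁻¹)
    right-handed substrate ⇌ achiral form (K = 0.480, k = 0.200 min⁻¹)
    achiral form → waste (k = 0.00910 min⁻¹)
    2 partner → self-condensation product (k = 12.0 L mol⁻¹ min⁻¹)
    gas ⇌ partner, rate k7*(csat - [partner]) (kL = 150 min⁻¹)
    partner ⇌ dormant form (K = 9.80, k = 0.120 min⁻¹)

In this flask the partner stands at 99.5% of the saturation concentration of gas at 10.0 min, and its step to self-condensation product makes no difference to that late excess. In this flask, substrates, achiral form and waste together hold 15.6% at 5.00 min. Halving that every 2.26 min gives 3.37% at 10 min, and the flask holds 3.55%.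

(The earlier runs and the new flask were generated by integration with made-up constants; scatter was added.)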